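28.6% of the electrophile is left after 6.00 d in Saturday's run, and 13.7% in Sunday's, which has more free base.

| flask | electrophile | nucleophile | free base | remark | time |
|---|---|---|---|---|---|
| Saturday's | 0.050 M | 1 equiv | 1.2 equiv | run made earlier |  |
| Sunday's | 0.050 M | 1 equiv | 5.5 equiv | run made earlier |  |
| red | 0.050 M | 1.00 equiv | 1.10 equiv |  | 8.0 d |
| blue | 0.050 M | 1.00 equiv | 4.40 equiv |  | 8.0 d |
| green | 0.050 M | 1.00 equiv | 2.20 equiv |  | 8.0 d |

| run | time / d | electrophile / % | product / % |
|---|---|---|---|
| Saturday's | 0.417 | 47.5 | 53.4 |
| Saturday's | 1.04 | 39.9 | 58.9 |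
| Saturday's | 2.50 | 36.4 | 68.2 |
| Saturday's | 6.00 | 28.6 | 71.8 |
| Sunday's | 0.625 | 41.0 | 59.1 |
| Sunday's | 2.08 | 26.7 | 73.3 |
| Sunday's | 4.00 | 20.5 | 79.8 |
| Sunday's | 6.00 | 13.7 | 83.5 |

(readings scatter by 1 percentage point)



* part of the electrophile that has reacted at the end, red
* part of the electrophile that has reacted at the end, blue
* part of the electrophile that has reacted at the end, green
* what raising the equivalents of free base from its lowest to its highest value here does to the part of the electrophile that has reacted (changes below 5 percentage points count as none) (no change / it rises / it falls)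

My own reckoning goes in powers of ten.

1. The tail slope is the number of powers of ten of electrophile lost per day after the fast first stretch. Saturday's, from its second reading to its last, is 0.0292 d⁻¹.
2. Sunday's, read the same way, is 0.0739 d⁻¹.
3. The base order of the tail is the logarithm of the ratio of slopes over the logarithm of the ratio of free base: 0.611.
4. Saturday's slope scaled by that order gives 0.0276 d⁻¹ for red, 0.0422 d⁻¹ for green and 0.0645 d⁻¹ for blue.
5. Saturday's tail, run back to zero time, gives an anchor of 42.8%.
6. From that anchor, 8.0 d of tail leaves 25.7% in red, 19.7% in green and 13.1% in blue.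

The weak link is the shared anchor. Sunday's tail runs back to 38.0%, lower than Saturday's. On a logarithmic scale of free base, green lies nearer Saturday's, and red stays there too. Blue lies nearer Sunday's, so blue takes Sunday's anchor and leaves 11.6%. The reckoning stands at 74.3% reacted in red, 80.3% in green and 88.4% in blue.

The forecast reads 74% for red, 80% for green and 88% for blue, and for the trend, it rises. Its ground: “The tail looks roughly first order when plotted as ln(electrophile).”

The flasks give 73.9% for red, 79.4% for green and 84.9% for blue. With more free base the part reacted: it rises, by 11 percentage points.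

    electrophile + nucleophile → acid set free + product (k = 6.97 M⁻¹ h⁻¹)
    nucleophile + acid set free ⇌ protonated nucleophile, settled at all times (K = 15700 M⁻¹)
    acid set free + free base ⇌ salt of the base (K = 161 M⁻¹, k = 27.1 M⁻¹ h⁻¹)

Blue's result, set against Sunday's anchor, reads a tail slope of 0.0501 d⁻¹, against the reckoned 0.0645 d⁻¹. The neighbour of green charged with 0.550 equiv of free base lies below both runs in base. The base order 0.611 gives it a slope of 0.0181 d⁻¹, and Saturday's anchor then leaves 30.7%. That neighbour flask holds 30.9% of its electrophile at 8.00 d.

The readings are simulated from invented constants; scatter was added.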